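Against the larch run, this flask holds half the starting material with the same reagent, protic impurity and initiator, and it stands for 20 h instead of 120 min.

| flask | starting material | reagent | protic impurity | initiator | remark | time |
|---|---|---|---|---|---|---|
| larch | 1.6 M | 0.80 M | 0.080 M | 120 mM | run made earlier |  |
| flask | 0.80 M | 0.800 M | 0.0800 M | 120 mM |  | 20 h |

larch run (percent of the starting material charged)

| time / min | product / % | quenched substrate / % |
|---|---|---|
| 20.0 | 3.6 | 2.0 |
| 40.0 | 6.6 | 3.7 |
| 60.0 | 9.2 | 2.4 |
| 80.0 | 14.7 | 4.2 |
| 90.0 | 12.8 | 5.6 |
| 120 | 17.9 | 4.4 |

(readings scatter by 1 percentage point)

- on the list of suspects stand: initiator -> 2 initiating radical; starting material + initiating radical -> chain carrier; reagent + chain carrier -> product + initiating radical; 2 initiating radical -> ended chains; starting material + protic impurity -> quenched substrate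

- concentration of product at 20 h, in M
- concentration of quenched substrate at 20 h, in M
- concentration of starting material at 20 h, in M

On the list of suspects, initiator gives initiating radicals, each radical turns starting material into chain carrier, reagent turns chain carrier into product and returns the radical, and two radicals end a chain. Protic impurity quenches starting material separately. I climb the time scales.

On the bottom rung I assume the radical holds a steady level (quasi-steady state), with its making balanced by pairs ending, so that level goes as the square root of initiator.

Next comes the quench. The first larch reading gives its time constant, with the scatter of one reading, and that constant should stretch as starting material falls: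

τ(larch) = 39.2 min, so τ(flask) ≈ 78.3 min

This is far shorter than the run, so I treat the quench as a correction and take 0.0800 M off the charge. That leaves 0.720 M for the chain, less than the reagent charged.

Above that stands the chain. With a steady radical, product follows starting material and not reagent while reagent lasts, so I carry the chain constant, the pseudo-first-order fraction of starting material taken per minute. The last larch reading gives, with the scatter of one reading:

chain constant = 0.00174 min⁻¹, a half-life of 6.64 h

The readings give no measure of initiator decay, so I hold initiator constant. For this flask I reckon:

starting material = 0.0893 M, product = 0.631 M, quenched substrate = 0.0800 M

The forecast gives 0.55 M product, 0.08 M quenched substrate and 0.17 M starting material, so its starting material stands higher than mine and its product lower, and it holds that initiator decay “would slow the late stage”.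

The flask gives 0.629 M product, 0.0795 M quenched substrate and 0.0919 M starting material.

    initiator → 2 initiating radical (k = 9.30 × 10⁻⁷ s⁻¹)
    starting material + initiating radical → chain carrier (k = 180 M⁻¹ s⁻¹)
    reagent + chain carrier → product + initiating radical (k = 91.0 M⁻¹ s⁻¹)
    2 initiating radical → ended chains (k = 4.40 × 10⁶ M⁻¹ s⁻¹)
    starting material + protic impurity → quenched substrate (k = 2.30 × 10⁻⁴ M⁻¹ s⁻¹)

In this flask, starting material has a half-life of 6.9 h by the chain step at 20.0 h, shorter than the run, which spans 2.90 such half-lives. For the same flask with 0.048 M of initiator, the square root lowers my chain constant to 0.00110 min⁻¹, from which I reckon 0.192 M of starting material, and that flask holds 0.196 M.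

(The readings stem from a simulated flask with constants of no real substance; scatter was added.)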